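**Strategy.** The cyclopentane is opened at the bond between its only unsubstituted ring carbon (C6, the CH2 flanked by the acyloxy-bearing C7) and C5, the ring carbon that carries the CH(CH2OH)2 branch. Read as a reduced malonate, that branch makes C5 the β-carbon of an alkylidene malonate and C6 a primary radical. One 5-exo-trig radical cyclisation of an acyclic iodide, whose stereotriad C7–C8–C9 lies equatorial in a chair transition state, closes the ring and sets C5. Malonate reduction, acetonide protection, debenzylation, double esterification with an acetal-masked (3S,4E) secoiridoid acid and one aqueous acid treatment complete the target.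

Key step: step 9

Remark on labels: ring carbons are called C5 (bears the branch, whose central carbon is C4), C6 (ring CH2), C7 (secondary acyloxy), C8 (methyl) and C9 (bears C1, the CH2O-acyl carbon).
Remark on the chemistry: both acyl groups are the same (3S,4E)-4-formyl-3-(2-oxoethyl)hex-4-enoyl unit; compounds 1, 2, 7, 13, 21, 22 and 24 are taken as commercial; the target is treated as the open tetra-aldehyde diol, which may equilibrate with hydrates in solution.

**Route**

Step 1
Reactants: 1 2-(benzyloxy)acetaldehyde; 2 dimethyl 2-ethylidenemalonate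
Product: 3 dimethyl 2-[(2R,3S)-3-(benzyloxy)-4-oxobutan-2-yl]malonate
Conditions: (R)-α,α-diphenylprolinol trimethylsilyl ether (20 mol %), PhCO2H (20 mol %), 2 (3 equiv), slow addition of 1, CHCl3, 4 °C; used directly
Reagents that add atoms: none
Why: Enamine-catalysed asymmetric Michael addition in which the (E)-enamine of 1, shielded on one face by the diphenyl(silyloxy)methyl group, should attack the ethylidene carbon of 2 through the usual open synclinal transition state and set both new centres as the syn adduct; the (R)-catalyst is the one whose shielding gives the (S)-configured benzyloxy carbon.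

Step 2
Reactants: 3 dimethyl 2-[(2R,3S)-3-(benzyloxy)-4-oxobutan-2-yl]malonate
Product: 5 methyl (4R,5S)-5-(benzyloxy)-4-methyl-2-oxotetrahydro-2H-pyran-3-carboxylate (C-3 epimers), via hydroxy diester 4 (not isolated)
Conditions: NaBH4, MeOH, 0 °C; then TsOH·H2O (cat.), toluene, 60 °C
Reagents that add atoms: none
Why: Chemoselective borohydride reduction of the aldehyde followed by acid-catalysed δ-lactonisation of the primary alcohol onto one ester group; no chain stereocentre is touched and the C-3 centre is erased in step 3.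

Step 3
Reactants: 5 methyl (4R,5S)-5-(benzyloxy)-4-methyl-2-oxotetrahydro-2H-pyran-3-carboxylate
Product: 6 (4R,5S)-5-(benzyloxy)-4-methyltetrahydro-2H-pyran-2-one
Conditions: LiCl, DMSO, H2O, 140 °C
Reagents that add atoms: none
Why: Krapcho dealkoxycarbonylation of the malonate-type lactone ester (chloride attacks the methyl group and the carboxylate loses CO2), which leaves the two ring stereocentres untouched.

Step 4
Reactants: 6 (4R,5S)-5-(benzyloxy)-4-methyltetrahydro-2H-pyran-2-one; 7 benzyl chloromethyl ether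
Product: 9 (3S,4R,5S)-5-(benzyloxy)-3-[(benzyloxy)methyl]-4-methyltetrahydro-2H-pyran-2-one, via lithium enolate 8 (not isolated)
Conditions: LiN(i-Pr)2, THF, −78 °C; then 7, DMPU, −78 to −40 °C
Reagents that add atoms: none
Why: Alkylation of the δ-lactone lithium enolate, in which the electrophile should approach anti to the neighbouring C-4 methyl group and give the 3,4-trans (all-equatorial, also thermodynamically preferred) lactone, so setting C9.

Step 5
Reactants: 9 (3S,4R,5S)-5-(benzyloxy)-3-[(benzyloxy)methyl]-4-methyltetrahydro-2H-pyran-2-one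
Product: 10 (2S,3R,4S)-4-(benzyloxy)-2-[(benzyloxy)methyl]-5-hydroxy-N-methoxy-N,3-dimethylpentanamide
Conditions: MeNH(OMe)·HCl, AlMe3, CH2Cl2, 0 °C to rt; aq. Rochelle salt
Reagents that add atoms: N,O-dimethylhydroxylamine hydrochloride, CNOC.Cl
Why: Aminolysis of the lactone by the aluminium amide (Weinreb amide formation) opens the ring, frees the primary C6 hydroxyl and gives an acyl group that reduces cleanly to the aldehyde, without touching a stereocentre.

Step 6
Reactants: 10 (2S,3R,4S)-4-(benzyloxy)-2-[(benzyloxy)methyl]-5-hydroxy-N-methoxy-N,3-dimethylpentanamide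
Product: 11 (2S,3R,4S)-4-(benzyloxy)-2-[(benzyloxy)methyl]-5-iodo-N-methoxy-N,3-dimethylpentanamide
Conditions: I2, PPh3, imidazole, CH2Cl2, 0 °C; used directly
Reagents that add atoms: iodine, II
Why: Appel iodination converts the primary alcohol into the iodide radical precursor by SN2 displacement of the alkoxyphosphonium ion, leaving the stereocentres untouched.

Step 7
Reactants: 11 (2S,3R,4S)-4-(benzyloxy)-2-[(benzyloxy)methyl]-5-iodo-N-methoxy-N,3-dimethylpentanamide
Product: 12 (2S,3R,4S)-4-(benzyloxy)-2-[(benzyloxy)methyl]-5-iodo-3-methylpentanal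
Conditions: i-Bu2AlH, THF, −78 °C; aq. Rochelle salt
Reagents that add atoms: none
Why: Reduction of the Weinreb amide stops at the chelated tetrahedral aluminate, which releases the α-branched aldehyde only on cold work-up, so the C9 centre should survive and the iodide is not reduced.

Step 8
Reactants: 12 (2S,3R,4S)-4-(benzyloxy)-2-[(benzyloxy)methyl]-5-iodo-3-methylpentanal; 13 dimethyl malonate
Product: 14 dimethyl 2-[(2S,3R,4S)-4-(benzyloxy)-2-[(benzyloxy)methyl]-5-iodo-3-methylpentylidene]malonate
Conditions: TiCl4, pyridine, THF, 0 °C to rt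
Reagents that add atoms: none
Why: Knoevenagel condensation under TiCl4/pyridine, whose weakly basic low-temperature conditions suit α-branched epimerisable aldehydes, installs the alkylidene malonate acceptor (the malonate carbon becomes the branch carbon C4).

Step 9
Reactants: 14 dimethyl 2-[(2S,3R,4S)-4-(benzyloxy)-2-[(benzyloxy)methyl]-5-iodo-3-methylpentylidene]malonate
Product: 17 dimethyl 2-[(1R,2S,3R,4R)-4-(benzyloxy)-2-[(benzyloxy)methyl]-3-methylcyclopentyl]malonate, via primary alkyl radical 15 (not isolated), via malonyl radical 16 (not isolated)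
Conditions: Bu3SnH (1.3 equiv, syringe pump), AIBN (0.1 equiv), toluene, 90 °C, 0.01 M
Reagents that add atoms: none
Why: The tributyltin radical abstracts iodine from 14 to give the primary radical 15 at C6, which adds to the β-carbon C5 of the alkylidene malonate to give the doubly ester-stabilised radical 16, and this is reduced by Bu3SnH to 17 while the chain is carried on. The closest known reaction type is the tin hydride mediated 5-hexenyl radical cyclisation onto an electron-poor alkene (intramolecular Giese addition). The cyclopentane closes in the 5-exo-trig mode. The new stereocentre C5 is controlled by the chair-like transition state in which the C7 benzyloxy, C8 methyl and C9 benzyloxymethyl groups are all pseudo-equatorial, which places the malonyl carbon trans to the C9 and C7 substituents and cis to the C8 methyl group, as in the target. The step needs cyclisation to outrun direct reduction of 15 and 6-endo attack; the nucleophilic primary radical should add very fast to the doubly activated alkene, slow addition of the stannane at high dilution keeps the hydrogen donor scarce, and polarity together with the exo preference directs attack to C5.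

Step 10
Reactants: 17 dimethyl 2-[(1R,2S,3R,4R)-4-(benzyloxy)-2-[(benzyloxy)methyl]-3-methylcyclopentyl]malonate
Product: 18 2-[(1R,2S,3R,4R)-4-(benzyloxy)-2-[(benzyloxy)methyl]-3-methylcyclopentyl]propane-1,3-diol
Conditions: LiAlH4, THF, 0 °C to reflux
Reagents that add atoms: none
Why: Hydride reduction of both ester groups turns the malonate into the 2-substituted propane-1,3-diol, while the benzyl ethers and all stereocentres are inert.

Step 11
Reactants: 18 2-[(1R,2S,3R,4R)-4-(benzyloxy)-2-[(benzyloxy)methyl]-3-methylcyclopentyl]propane-1,3-diol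
Product: 19 5-[(1R,2S,3R,4R)-4-(benzyloxy)-2-[(benzyloxy)methyl]-3-methylcyclopentyl]-2,2-dimethyl-1,3-dioxane
Conditions: 2,2-dimethoxypropane, PPTS (cat.), acetone, rt
Reagents that add atoms: 2,2-dimethoxypropane, COC(C)(C)OC
Why: Acid-catalysed transketalisation closes the six-membered acetonide on the 1,3-diol, which blocks these two primary hydroxyls for the esterification.

Step 12
Reactants: 19 5-[(1R,2S,3R,4R)-4-(benzyloxy)-2-[(benzyloxy)methyl]-3-methylcyclopentyl]-2,2-dimethyl-1,3-dioxane
Product: 20 (1R,2R,3S,4R)-4-(2,2-dimethyl-1,3-dioxan-5-yl)-3-(hydroxymethyl)-2-methylcyclopentan-1-ol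
Conditions: H2 (1 atm), Pd/C (10 %), EtOAc, rt
Reagents that add atoms: none
Why: Hydrogenolysis of both benzyl ethers under neutral conditions frees exactly the primary (C1) and secondary (C7) hydroxyls that are to be acylated and leaves the acetonide intact.

Step 13
Reactants: 21 methyl acrylate; 22 4,4-diethoxybut-1-ene
Product: 23 methyl (E)-5,5-diethoxypent-2-enoate
Conditions: second-generation Grubbs catalyst RuCl2(=CHPh)(PCy3)(H2IMes) (3 mol %), 21 (3 equiv), CH2Cl2, 40 °C
Reagents that add atoms: none
Why: Olefin cross-metathesis of a terminal alkene with an excess of the acrylate partner should give the (E)-enoate selectively.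

Step 14
Reactants: 23 methyl (E)-5,5-diethoxypent-2-enoate; 24 (Z)-but-2-en-2-ylboronic acid
Product: 25 methyl (3S,4E)-3-(2,2-diethoxyethyl)-4-methylhex-4-enoate
Conditions: [Rh(OH)((R)-BINAP)]2 (3 mol % Rh), 24 (3 equiv), 1,4-dioxane/H2O (10:1), 50 °C
Reagents that add atoms: none
Why: Rhodium-catalysed asymmetric conjugate addition in which the alkenyl complex of monovalent rhodium with (R)-BINAP should insert the (E)-enoate on the face dictated by the ligand and set the (S) centre, the alkene geometry of 24 being retained.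

Step 15
Reactants: 25 methyl (3S,4E)-3-(2,2-diethoxyethyl)-4-methylhex-4-enoate
Product: 27 methyl (3S,4E)-3-(2,2-diethoxyethyl)-4-formylhex-4-enoate, via allylic alcohol 26 (not isolated)
Conditions: SeO2 (0.5 equiv), t-BuOOH (anhydrous, 3 equiv), CH2Cl2, rt; then MnO2, CH2Cl2, rt
Reagents that add atoms: tert-butyl hydroperoxide, CC(C)(C)OO; selenium dioxide, O=[Se]=O
Why: Riley allylic oxidation, in which the ene reaction of SeO2 at the less substituted alkene carbon and the [2,3]-sigmatropic shift oxidise the methyl group on the more substituted alkene carbon and return the double bond with the oxygenated carbon trans to the terminal methyl group; MnO2 then takes the allylic alcohol to the thermodynamically favoured (E)-enal.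

Step 16
Reactants: 27 methyl (3S,4E)-3-(2,2-diethoxyethyl)-4-formylhex-4-enoate
Product: 28 (3S,4E)-3-(2,2-diethoxyethyl)-4-formylhex-4-enoic acid
Conditions: LiOH·H2O, THF/H2O, 0 °C; aq. NaH2PO4 to pH 5
Reagents that add atoms: lithium hydroxide, [Li+].[OH-]
Why: Saponification of the methyl ester at 0 °C with buffered acidification gives the acid while the acetal survives, and the stereocentre, which is not α to a carbonyl group, cannot epimerise.

Step 17
Reactants: 20 (1R,2R,3S,4R)-4-(2,2-dimethyl-1,3-dioxan-5-yl)-3-(hydroxymethyl)-2-methylcyclopentan-1-ol; 28 (3S,4E)-3-(2,2-diethoxyethyl)-4-formylhex-4-enoic acid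
Product: 29 (1R,2R,3S,4R)-4-(2,2-dimethyl-1,3-dioxan-5-yl)-3-({[(3S,4E)-3-(2,2-diethoxyethyl)-4-formylhex-4-enoyl]oxy}methyl)-2-methylcyclopentyl (3S,4E)-3-(2,2-diethoxyethyl)-4-formylhex-4-enoate
Conditions: 28 (2.6 equiv), EDC·HCl (3 equiv), DMAP (0.5 equiv), CH2Cl2, 0 °C to rt
Reagents that add atoms: none
Why: Steglich esterification, in which the carbodiimide-activated acid is transferred by DMAP to the primary and the secondary hydroxyl of 20, the only free hydroxyls present.

Step 18
Reactants: 29 the bis-ester of step 17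
Product: 30 (1R,2R,3S,4R)-4-(1,3-dihydroxypropan-2-yl)-3-({[(3S,4E)-4-formyl-3-(2-oxoethyl)hex-4-enoyl]oxy}methyl)-2-methylcyclopentyl (3S,4E)-4-formyl-3-(2-oxoethyl)hex-4-enoate
Conditions: AcOH/H2O/THF (3:1:1), 35 °C
Reagents that add atoms: water, O
Why: Aqueous acid hydrolyses the two diethyl acetals and the acetonide in one operation, the water-rich medium disfavouring re-acetalisation of the liberated aldehydes with the 1,3-diol, and the esters and enals should be stable under these conditions.

**Compound list**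

1 | 2-(benzyloxy)acetaldehyde | O=CCOCc1ccccc1 | starting material
2 | dimethyl 2-ethylidenemalonate | CC=C(C(=O)OC)C(=O)OC | starting material
3 | dimethyl 2-[(2R,3S)-3-(benzyloxy)-4-oxobutan-2-yl]malonate | COC(=O)C(C(=O)OC)[C@@H](C)[C@H](OCc1ccccc1)C=O | intermediate
4 | dimethyl 2-[(2R,3S)-3-(benzyloxy)-4-hydroxybutan-2-yl]malonate | COC(=O)C(C(=O)OC)[C@@H](C)[C@H](OCc1ccccc1)CO | intermediate
5 | methyl (4R,5S)-5-(benzyloxy)-4-methyl-2-oxotetrahydro-2H-pyran-3-carboxylate (C-3 epimers) | COC(=O)C1[C@@H](C)[C@H](OCc2ccccc2)COC1=O | intermediate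
6 | (4R,5S)-5-(benzyloxy)-4-methyltetrahydro-2H-pyran-2-one | O=C1C[C@@H](C)[C@H](OCc2ccccc2)CO1 | intermediate
7 | benzyl chloromethyl ether | ClCOCc1ccccc1 | starting material
8 | lithium enolate of lactone 6 | [Li+].[O-]C1=C[C@@H](C)[C@H](OCc2ccccc2)CO1 | intermediate
9 | (3S,4R,5S)-5-(benzyloxy)-3-[(benzyloxy)methyl]-4-methyltetrahydro-2H-pyran-2-one | c1ccccc1COC[C@@H](C2=O)[C@@H](C)[C@H](OCc3ccccc3)CO2 | intermediate
10 | (2S,3R,4S)-4-(benzyloxy)-2-[(benzyloxy)methyl]-5-hydroxy-N-methoxy-N,3-dimethylpentanamide | c1ccccc1COC[C@@H](C(=O)N(C)OC)[C@@H](C)[C@H](OCc2ccccc2)CO | intermediate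
11 | (2S,3R,4S)-4-(benzyloxy)-2-[(benzyloxy)methyl]-5-iodo-N-methoxy-N,3-dimethylpentanamide | c1ccccc1COC[C@@H](C(=O)N(C)OC)[C@@H](C)[C@H](OCc2ccccc2)CI | intermediate
12 | (2S,3R,4S)-4-(benzyloxy)-2-[(benzyloxy)methyl]-5-iodo-3-methylpentanal | c1ccccc1COC[C@@H](C=O)[C@@H](C)[C@H](OCc2ccccc2)CI | intermediate
13 | dimethyl malonate | COC(=O)CC(=O)OC | starting material
14 | dimethyl 2-[(2S,3R,4S)-4-(benzyloxy)-2-[(benzyloxy)methyl]-5-iodo-3-methylpentylidene]malonate | c1ccccc1COC[C@@H](C=C(C(=O)OC)C(=O)OC)[C@@H](C)[C@H](OCc2ccccc2)CI | intermediate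
15 | C6-centred primary radical formed from 14 by loss of iodine | c1ccccc1COC[C@@H](C=C(C(=O)OC)C(=O)OC)[C@@H](C)[C@H](OCc2ccccc2)[CH2] | intermediate
16 | malonyl radical formed by 5-exo closure of 15 | c1ccccc1COC[C@@H]1[C@@H](C)[C@H](OCc2ccccc2)C[C@H]1[C](C(=O)OC)C(=O)OC | intermediate
17 | dimethyl 2-[(1R,2S,3R,4R)-4-(benzyloxy)-2-[(benzyloxy)methyl]-3-methylcyclopentyl]malonate | c1ccccc1COC[C@@H]1[C@@H](C)[C@H](OCc2ccccc2)C[C@H]1C(C(=O)OC)C(=O)OC | intermediate
18 | 2-[(1R,2S,3R,4R)-4-(benzyloxy)-2-[(benzyloxy)methyl]-3-methylcyclopentyl]propane-1,3-diol | c1ccccc1COC[C@@H]1[C@@H](C)[C@H](OCc2ccccc2)C[C@H]1C(CO)CO | intermediate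
19 | 5-[(1R,2S,3R,4R)-4-(benzyloxy)-2-[(benzyloxy)methyl]-3-methylcyclopentyl]-2,2-dimethyl-1,3-dioxane | c1ccccc1COC[C@@H]1[C@@H](C)[C@H](OCc2ccccc2)C[C@H]1C3COC(C)(C)OC3 | intermediate
20 | (1R,2R,3S,4R)-4-(2,2-dimethyl-1,3-dioxan-5-yl)-3-(hydroxymethyl)-2-methylcyclopentan-1-ol | OC[C@@H]1[C@@H](C)[C@H](O)C[C@H]1C2COC(C)(C)OC2 | intermediate
21 | methyl acrylate | C=CC(=O)OC | starting material
22 | 4,4-diethoxybut-1-ene | C=CCC(OCC)OCC | starting material
23 | methyl (E)-5,5-diethoxypent-2-enoate | CCOC(C/C=C/C(=O)OC)OCC | intermediate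
24 | (Z)-but-2-en-2-ylboronic acid | C/C=C(\C)B(O)O | starting material
25 | methyl (3S,4E)-3-(2,2-diethoxyethyl)-4-methylhex-4-enoate | C/C=C(\C)[C@@H](CC(OCC)OCC)CC(=O)OC | intermediate
26 | methyl (3S,4E)-3-(2,2-diethoxyethyl)-4-(hydroxymethyl)hex-4-enoate | C/C=C(/CO)[C@@H](CC(OCC)OCC)CC(=O)OC | intermediate
27 | methyl (3S,4E)-3-(2,2-diethoxyethyl)-4-formylhex-4-enoate | C/C=C(/C=O)[C@@H](CC(OCC)OCC)CC(=O)OC | intermediate
28 | (3S,4E)-3-(2,2-diethoxyethyl)-4-formylhex-4-enoic acid | C/C=C(/C=O)[C@@H](CC(OCC)OCC)CC(=O)O | intermediate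
29 | (1R,2R,3S,4R)-4-(2,2-dimethyl-1,3-dioxan-5-yl)-3-({[(3S,4E)-3-(2,2-diethoxyethyl)-4-formylhex-4-enoyl]oxy}methyl)-2-methylcyclopentyl (3S,4E)-3-(2,2-diethoxyethyl)-4-formylhex-4-enoate | C/C=C(/C=O)[C@@H](CC(OCC)OCC)CC(=O)OC[C@@H]1[C@@H](C)[C@H](OC(=O)C[C@H](CC(OCC)OCC)/C(C=O)=C\C)C[C@H]1C2COC(C)(C)OC2 | intermediate
30 | (1R,2R,3S,4R)-4-(1,3-dihydroxypropan-2-yl)-3-({[(3S,4E)-4-formyl-3-(2-oxoethyl)hex-4-enoyl]oxy}methyl)-2-methylcyclopentyl (3S,4E)-4-formyl-3-(2-oxoethyl)hex-4-enoate | C/C=C(/C=O)[C@@H](CC=O)CC(=O)OC[C@@H]1[C@@H](C)[C@H](OC(=O)C[C@H](CC=O)/C(C=O)=C\C)C[C@H]1C(CO)CO | target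

**Step count**

Total: 18 steps. Longest linear sequence: 14 steps (steps 1 to 12, then 17 and 18); the acid 28 is made in 4 steps (13 to 16).

**Steps most likely to fail**

Step 1. Self-aldol reaction of 1 may outrun the slow Michael addition to the weakly electrophilic acceptor, and enamine-mediated epimerisation may erode the syn ratio. The fallback builds the lactone by ring-closing metathesis and a substrate-controlled cuprate addition. It leaves the route before 3 (1 and 2 are not used), sets out from commercial (S)-but-3-ene-1,2-diol F1 and comes back at lactone 6. F1 is acylated at the primary hydroxyl (acryloyl chloride, 2,4,6-collidine, CH2Cl2, −78 °C) to (S)-2-hydroxybut-3-en-1-yl acrylate F2. The secondary hydroxyl is benzylated under acid catalysis (benzyl 2,2,2-trichloroacetimidate, TfOH cat.) to (S)-2-(benzyloxy)but-3-en-1-yl acrylate F3. Ring-closing metathesis with the second-generation Grubbs catalyst should give (S)-5-(benzyloxy)-5,6-dihydro-2H-pyran-2-one F4, and Me2CuLi (TMSCl, THF, −78 °C) should add anti to the benzyloxy group to give 6.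

Step 15. SeO2 may attack another allylic position or over-oxidise, and the selenous acid formed may hydrolyse the diethyl acetal. The fallback brings the oxygen in with the alkenyl nucleophile instead of by C–H oxidation. It sets out from enoate 23 and comes back at allylic alcohol 26, which is then oxidised with MnO2 to 27 as in step 15. Crotonaldehyde is α-iodinated (I2, pyridine) to (Z)-2-iodobut-2-enal F5 and reduced (NaBH4, CeCl3·7H2O, MeOH) to (Z)-2-iodobut-2-en-1-ol F6. Miyaura borylation (B2pin2, PdCl2(dppf), KOAc, DMSO, 80 °C) with retention of geometry should give (E)-2-(4,4,5,5-tetramethyl-1,3,2-dioxaborolan-2-yl)but-2-en-1-ol F7. The rhodium/(R)-BINAP conjugate addition of step 14, run with F7 and 23, should give 26 directly, with the methyl group already cis to the stereocentre.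

Step 8. The α-stereocentre of aldehyde 12 may epimerise, benzyl alcohol may be lost by β-elimination, or the iodide may alkylate pyridine under the Lewis-acidic condensation. The fallback makes the acceptor under neutral conditions and adds the second hydroxymethyl carbon after ring closure. It sets out from aldehyde 12 and comes back at diol 18. Wittig reaction of 12 with Ph3P=CHCO2Me (CH2Cl2, rt) should give methyl (2E,4S,5R,6S)-6-(benzyloxy)-4-[(benzyloxy)methyl]-7-iodo-5-methylhept-2-enoate F8. The tin hydride cyclisation of step 9 (same 5-exo-trig closure, same chair) should give methyl 2-[(1S,2S,3R,4R)-4-(benzyloxy)-2-[(benzyloxy)methyl]-3-methylcyclopentyl]acetate F9. Aldol reaction of its lithium enolate with gaseous formaldehyde (LiN(i-Pr)2, THF, −78 °C) should give methyl 2-[(1R,2S,3R,4R)-4-(benzyloxy)-2-[(benzyloxy)methyl]-3-methylcyclopentyl]-3-hydroxypropanoate F10; either configuration at the new centre serves, because that carbon becomes the symmetric branch carbon. LiAlH4 then gives 18.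

Further compounds
F1 | step 1 | (S)-but-3-ene-1,2-diol | C=C[C@H](O)CO
F2 | step 1 | (S)-2-hydroxybut-3-en-1-yl acrylate | C=CC(=O)OC[C@@H](O)C=C
F3 | step 1 | (S)-2-(benzyloxy)but-3-en-1-yl acrylate | C=CC(=O)OC[C@@H](OCc1ccccc1)C=C
F4 | step 1 | (S)-5-(benzyloxy)-5,6-dihydro-2H-pyran-2-one | O=C1C=C[C@H](OCc2ccccc2)CO1
F5 | step 15 | (Z)-2-iodobut-2-enal | C/C=C(\I)C=O
F6 | step 15 | (Z)-2-iodobut-2-en-1-ol | C/C=C(\I)CO
F7 | step 15 | (E)-2-(4,4,5,5-tetramethyl-1,3,2-dioxaborolan-2-yl)but-2-en-1-ol | C/C=C(/CO)B1OC(C)(C)C(C)(C)O1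
F8 | step 8 | methyl (2E,4S,5R,6S)-6-(benzyloxy)-4-[(benzyloxy)methyl]-7-iodo-5-methylhept-2-enoate | c1ccccc1COC[C@@H](/C=C/C(=O)OC)[C@@H](C)[C@H](OCc2ccccc2)CI
F9 | step 8 | methyl 2-[(1S,2S,3R,4R)-4-(benzyloxy)-2-[(benzyloxy)methyl]-3-methylcyclopentyl]acetate | c1ccccc1COC[C@@H]1[C@@H](C)[C@H](OCc2ccccc2)C[C@H]1CC(=O)OC
F10 | step 8 | methyl 2-[(1R,2S,3R,4R)-4-(benzyloxy)-2-[(benzyloxy)methyl]-3-methylcyclopentyl]-3-hydroxypropanoate (both epimers at the carbinol-bearing carbon) | c1ccccc1COC[C@@H]1[C@@H](C)[C@H](OCc2ccccc2)C[C@H]1C(CO)C(=O)OC
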